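A direct plan would take all seven rings from benzene building blocks, keep every hydroxyl as a benzyl ether and use 2-(benzyloxy)-4,6-difluorobenzaldehyde A1 as ring D. The perbenzylated A–B–C trimer phenol A2 would displace the fluorine para to the formyl group and the E–F–G trimer phenol A3 the ortho fluorine. A peracid would turn the formyl group of the heptamer aldehyde A4 into the last hydroxyl, and hydrogenolysis would finish.
Its weakest steps would be:
- The twofold fluoride displacement on A1 by A2 and A3: all material converges on a choice between two fluorines by very bulky phenoxides, and the second displacement must occur on a ring already deactivated by an aryloxy and a benzyloxy group.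
- The copper-mediated etherifications that install the pentaoxygenated rings C and E in A2 and A3: each joins a di-ortho-substituted partner, and each of these rings first costs a formylation or bromination, a demethylation and a rebenzylation.
- The five peracid conversions of formyl into hydroxyl, the last on A4 with seven electron-rich rings: they build no bond of the skeleton and expose polyalkoxyarenes to an oxidant late.

**Retrosynthetic overview**
Rings are lettered A to G along the chain; rings C and E are the two pentaoxygenated rings, each with aryloxy groups on the neighbouring carbons C1 and C6, one C–H (C2) and three hydroxyls (C3 to C5).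
These two rings are closed, not bought: a Danheiser benzannulation inserts the two carbons of an aryl ethynyl ether (C1, C2) into a squaric-acid-derived 2-aryloxy-3,4-dimethoxycyclobutenone (C3 to C6), forming the C2–C3 and C1–C6 bonds.
Ring C is closed first and joins A–B (ethynyl ether on the ring B oxygen) to ring D (cyclobutenone on its C1 oxygen); ring E is closed second and joins A–B–C–D (ethynyl ether on the C5 oxygen of ring D) to F–G (cyclobutenone on the ring F oxygen).
No phenoxide has to choose between two fluorines and no C–O bond is made at rings C or E; the only two copper couplings (A–O–B, F–O–G) go onto bromides flanked by hydrogens. No oligomer meets a peracid, and catalogue methyl ethers are carried to one final BBr3 cleavage.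

Key step: step 17

Remark: the six starting materials are taken as catalogue compounds; ring D is numbered with C1 bound to the ring C oxygen and C5 to the ring E oxygen; the dichlorovinyl ethers are drawn as (E) isomers (anti addition to dichloroacetylene) and the cyclobutenones are racemic, neither of which bears on the achiral target.

**Route**

Step 1
Reactants: 1 4-bromo-2,6-dimethoxyphenol
Product: 2 5-bromo-2-[(E)-1,2-dichloroethenyloxy]-1,3-dimethoxybenzene
Conditions: trichloroethylene (1.5 equiv), K2CO3, DMF, 70 °C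
Reagents that add atoms: trichloroethylene, ClC=C(Cl)Cl
Why: Base-mediated addition of the phenoxide to dichloroacetylene formed in situ from trichloroethylene should give the (E)-1,2-dichlorovinyl ether, which serves at once as the phenol protecting group and as the latent ethynyl ether, while the aryl bromide is inert.

Step 2
Reactants: 2 5-bromo-2-[(E)-1,2-dichloroethenyloxy]-1,3-dimethoxybenzene; 3 2,4,6-trimethoxyphenol
Product: 4 2-[(E)-1,2-dichloroethenyloxy]-1,3-dimethoxy-5-(2,4,6-trimethoxyphenoxy)benzene (A–B dichlorovinyl ether)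
Conditions: CuI (10 mol %), picolinic acid (20 mol %), K3PO4, DMSO, 90 °C, argon
Reagents that add atoms: none
Why: Ullmann-type diaryl ether synthesis between a di-ortho-substituted phenol and a bromide flanked by two hydrogens, the case the picolinate-ligated copper catalyst handles, with the vinylic C–Cl bonds far less reactive than the aryl bromide and too weakly acidic for phosphate.

Step 3
Reactants: 4 A–B dichlorovinyl ether
Product: 6 2-(ethynyloxy)-1,3-dimethoxy-5-(2,4,6-trimethoxyphenoxy)benzene (A–B ethynyl ether), via lithium acetylide 5 (not isolated)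
Conditions: n-BuLi (2.3 equiv), THF, −78 → −40 °C; then MeOH, −78 °C; kept as a toluene solution
Reagents that add atoms: none
Why: Elimination of HCl to the chloroalkynyl ether followed by chlorine–lithium exchange and protonation should give the terminal ynol ether, which as an aryl ether has no β-hydrogen on the oxygen substituent and cannot fragment to a ketene by a retro-ene reaction.

Step 4
Reactants: 7 3-hydroxy-4,5-dimethoxybenzaldehyde
Product: 8 3-[(E)-1,2-dichloroethenyloxy]-4,5-dimethoxybenzaldehyde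
Conditions: trichloroethylene (1.5 equiv), K2CO3, DMF, 70 °C
Reagents that add atoms: trichloroethylene, ClC=C(Cl)Cl
Why: The same phenoxide addition to dichloroacetylene as in step 1 masks the ring D oxygen that will later carry the ethynyl group, and the aldehyde is untouched by carbonate.

Step 5
Reactants: 8 3-[(E)-1,2-dichloroethenyloxy]-4,5-dimethoxybenzaldehyde
Product: 10 3-[(E)-1,2-dichloroethenyloxy]-4,5-dimethoxyphenol (ring D phenol), via aryl formate 9 (not isolated)
Conditions: mCPBA (1.3 equiv), CH2Cl2, 0 °C → rt; then K2CO3 (cat.), MeOH, rt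
Reagents that add atoms: mCPBA, O=C(OO)c1cccc(Cl)c1
Why: Baeyer–Villiger form of the Dakin oxidation on a monomer: the aryl group with a para methoxy group migrates in preference to hydrogen, the electron-poor dichlorovinyl ether is not epoxidised, and the formate is removed by methanolysis.

Step 6
Reactants: 10 ring D phenol; 11 squaric acid dichloride (3,4-dichlorocyclobut-3-ene-1,2-dione)
Product: 13 3-{3-[(E)-1,2-dichloroethenyloxy]-4,5-dimethoxyphenoxy}-4-methoxycyclobut-3-ene-1,2-dione (ring D mixed squarate), via chlorosquarate 12 (not isolated)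
Conditions: 11 (1.05 equiv), i-Pr2NEt (1.0 equiv), CH2Cl2, −78 °C; then MeOH (1.1 equiv), i-Pr2NEt (1.0 equiv), −40 → 0 °C
Reagents that add atoms: methanol, CO
Why: Two successive addition–eliminations on a vinylogous acid chloride: the first substitution deactivates the second chloride, so the unhindered phenol and then methanol can be introduced one after the other.

Step 7
Reactants: 13 ring D mixed squarate
Product: 14 (±)-2-{3-[(E)-1,2-dichloroethenyloxy]-4,5-dimethoxyphenoxy}-4-hydroxy-3-methoxycyclobut-2-en-1-one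
Conditions: LiAlH(O-t-Bu)3 (1.05 equiv), THF, −78 °C; pH 7 phosphate buffer
Reagents that add atoms: none
Why: 1,2-Reduction of one squarate carbonyl by a bulky hydride should occur at the carbonyl that is vinylogous to the poorer donor (aryloxy) and flanked by the smaller methoxy group, leaving the carbonyl next to the aryloxy carbon; the new stereocentre forms as a racemate and is erased in step 14.

Step 8
Reactants: 14 the hydroxycyclobutenone of step 7
Product: 15 (±)-2-{3-[(E)-1,2-dichloroethenyloxy]-4,5-dimethoxyphenoxy}-3,4-dimethoxycyclobut-2-en-1-one (ring D cyclobutenone)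
Conditions: MeI (10 equiv), Ag2O (1.5 equiv), CaSO4, MeCN, rt, dark
Reagents that add atoms: iodomethane, CI
Why: Purdie methylation under neutral conditions caps the allylic hydroxyl without acid, which would expel methanol, and without base, which would open the ring, and so prevents rearrangement to a butenolide when the ring is opened thermally.

Step 9
Reactants: 16 2,6-dimethoxyphenol; 17 5-bromo-1,2,3-trimethoxybenzene
Product: 18 5-(2,6-dimethoxyphenoxy)-1,2,3-trimethoxybenzene (F–G ether)
Conditions: CuI (10 mol %), picolinic acid (20 mol %), K3PO4, DMSO, 100 °C, argon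
Reagents that add atoms: none
Why: Ullmann-type diaryl ether synthesis of an electron-rich di-ortho-substituted phenol with a bromide flanked by two hydrogens, the polarity that puts the steric load on the nucleophile only.

Step 10
Reactants: 18 F–G ether
Product: 20 3,5-dimethoxy-4-(3,4,5-trimethoxyphenoxy)phenol (F–G phenol), via arylboronate 19 (not isolated)
Conditions: [Ir(OMe)(cod)]2 (1.5 mol %), 4,4'-di-tert-butyl-2,2'-bipyridine (3 mol %), B2pin2 (1.0 equiv), THF, 80 °C; then KHSO5 (as 2KHSO5·KHSO4·K2SO4), acetone–H2O, 0 °C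
Reagents that add atoms: bis(pinacolato)diboron, CC1(C)OB(OC1(C)C)B1OC(C)(C)C(C)(C)O1; potassium peroxymonosulfate, [K+].[O-]S(=O)(=O)OO
Why: Sterically controlled iridium-catalysed C–H borylation followed by ipso oxidation: the only C–H bond of 18 with no ortho substituent is the one para to the ether oxygen on ring F, so the hydroxyl enters there without any formyl or halogen handle.

Step 11
Reactants: 20 F–G phenol; 11 squaric acid dichloride
Product: 22 3-[3,5-dimethoxy-4-(3,4,5-trimethoxyphenoxy)phenoxy]-4-methoxycyclobut-3-ene-1,2-dione (F–G mixed squarate), via chlorosquarate 21 (not isolated)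
Conditions: 11 (1.05 equiv), i-Pr2NEt (1.0 equiv), CH2Cl2, −78 °C; then MeOH (1.1 equiv), i-Pr2NEt (1.0 equiv), −40 → 0 °C
Reagents that add atoms: methanol, CO
Why: The same sequential addition–elimination on the vinylogous acid chloride as in step 6, here with a phenol flanked by two hydrogens.

Step 12
Reactants: 22 F–G mixed squarate
Product: 23 (±)-2-[3,5-dimethoxy-4-(3,4,5-trimethoxyphenoxy)phenoxy]-4-hydroxy-3-methoxycyclobut-2-en-1-one
Conditions: LiAlH(O-t-Bu)3 (1.05 equiv), THF, −78 °C; pH 7 phosphate buffer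
Reagents that add atoms: none
Why: Regioselective 1,2-reduction as in step 7, at the carbonyl vinylogous to the aryloxy group and next to the methoxy carbon; the racemic stereocentre is erased in step 17.

Step 13
Reactants: 23 the hydroxycyclobutenone of step 12
Product: 24 (±)-2-[3,5-dimethoxy-4-(3,4,5-trimethoxyphenoxy)phenoxy]-3,4-dimethoxycyclobut-2-en-1-one (F–G cyclobutenone)
Conditions: MeI (10 equiv), Ag2O (1.5 equiv), CaSO4, MeCN, rt, dark
Reagents that add atoms: iodomethane, CI
Why: Purdie methylation under neutral conditions, as in step 8.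

Step 14
Reactants: 6 A–B ethynyl ether; 15 ring D cyclobutenone
Product: 29 A–B–C–D tetramer phenol 4-{3-[(E)-1,2-dichloroethenyloxy]-4,5-dimethoxyphenoxy}-5-[2,6-dimethoxy-4-(2,4,6-trimethoxyphenoxy)phenoxy]-2,3-dimethoxyphenol, via vinylketene 25 (not isolated), via vinylcyclobutenone 26 (not isolated), via dienylketene 27 (not isolated), via cyclohexadienone 28 (not isolated)
Conditions: 6 (1.3 equiv), toluene, 80 → 110 °C, argon; then K2CO3, MeOH, rt (cleaves any aryl ester formed from product and ketene)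
Reagents that add atoms: none
Why: Danheiser benzannulation (4π opening of 15 to 25, regioselective [2+2] cycloaddition with the ynol ether to 26, 4π opening to 27, 6π closure to 28 and enolisation): the oxygen-bearing alkyne carbon bonds to the aryloxy-bearing ketene carbon, so ring C should form with the ring B and ring D oxygens on neighbouring carbons and the hydrogen at C2, and the racemic stereocentre of 15 disappears on aromatisation.

Step 15
Reactants: 29 A–B–C–D tetramer phenol
Product: 30 A–B–C–D tetramer methyl ether, 1,2,3-trimethoxy-4-{3-[(E)-1,2-dichloroethenyloxy]-4,5-dimethoxyphenoxy}-5-[2,6-dimethoxy-4-(2,4,6-trimethoxyphenoxy)phenoxy]benzene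
Conditions: MeI, K2CO3, acetone, 50 °C
Reagents that add atoms: iodomethane, CI
Why: Williamson ether synthesis on the only free hydroxyl, so that no phenoxide consumes base in step 16 and no phenol intercepts the ketene in step 17.

Step 16
Reactants: 30 A–B–C–D tetramer methyl ether
Product: 32 A–B–C–D tetramer ethynyl ether (ring D carries O–C≡CH at C5), via lithium acetylide 31 (not isolated)
Conditions: n-BuLi (2.3 equiv), THF, −78 → −40 °C; then MeOH, −78 °C; kept as a toluene solution
Reagents that add atoms: none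
Why: The same elimination and chlorine–lithium exchange as in step 3, which at −78 °C should outrun ortho-lithiation of the methoxyarene rings.

Step 17
Reactants: 32 A–B–C–D tetramer ethynyl ether; 24 F–G cyclobutenone
Product: 37 heptadeca-O-methyl heptamer phenol (all hydroxyls of the target as methyl ethers except C3–OH of ring E), via vinylketene 33 (not isolated), via vinylcyclobutenone 34 (not isolated), via dienylketene 35 (not isolated), via cyclohexadienone 36 (not isolated)
Conditions: 24 (1.3 equiv), toluene, 80 → 110 °C, argon; then K2CO3, MeOH, rt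
Reagents that add atoms: none
Why: Danheiser benzannulation: 24 opens by 4π electrocyclic ring opening (the C4 methoxy group turning outward) to vinylketene 33, whose carbonyl carbon is attacked by the unsubstituted alkyne carbon of 32 in a [2+2] cycloaddition to vinylcyclobutenone 34, which opens to dienylketene 35, closes to cyclohexadienone 36 and enolises to phenol 37. The closest known reaction type is the benzannulation of cyclobutenones with alkoxyacetylenes to resorcinol monoethers, here run with an aryl ethynyl ether and a squarate-derived 2-aryloxycyclobutenone. Ring E is the only ring that remains closed; it forms by a thermal 6π disrotatory electrocyclisation of the (Z)-dienylketene, with the alkyne carbons as C1 and C2, the former carbonyl carbon as C3 and the other three cyclobutenone carbons as C6, C5 and C4. The stereocentres of 24, 34 and 36 are racemic and vanish on aromatisation, so none needs control. The step needs regioselectivity in the [2+2] event, secured by the polarisation of the ynol ether, which places the ring D oxygen at C1 next to the ring F oxygen at C6 and the hydrogen at C2; it also needs the ketene to be trapped before it recloses or acylates a phenol, for which 32 carries no free hydroxyl and an unhindered terminal alkyne carbon. In one operation the pentaoxygenated ring E is created with both aryloxy groups in place and the A–B–C–D tetramer is joined to the F–G dimer without a C–O coupling at a hindered carbon.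

Step 18
Reactants: 37 heptadeca-O-methyl heptamer phenol
Product: 38 CNP0130704.0 (target)
Conditions: BBr3 (60 equiv), CH2Cl2, −78 °C → rt, argon; then H2O, 0 °C; EtOAc extraction and size-exclusion chromatography in MeOH under argon
Reagents that add atoms: none
Why: Lewis-acid cleavage of aryl methyl ethers by bromide attack on the methyl carbon of each boron complex should remove all seventeen methyl groups and leave the six diaryl ether bonds, the acidic medium protecting the pyrogallol-type rings from air oxidation.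

**Compound list**
1 | 4-bromo-2,6-dimethoxyphenol | Oc1c(OC)cc(Br)cc1OC | starting material
2 | 5-bromo-2-[(E)-1,2-dichloroethenyloxy]-1,3-dimethoxybenzene | Cl/C=C(/Cl)Oc1c(OC)cc(Br)cc1OC | intermediate
3 | 2,4,6-trimethoxyphenol | Oc1c(OC)cc(OC)cc1OC | starting material
4 | 2-[(E)-1,2-dichloroethenyloxy]-1,3-dimethoxy-5-(2,4,6-trimethoxyphenoxy)benzene (A–B dichlorovinyl ether) | Cl/C=C(/Cl)Oc1c(OC)cc(Oc2c(OC)cc(OC)cc2OC)cc1OC | intermediate
5 | lithium [2,6-dimethoxy-4-(2,4,6-trimethoxyphenoxy)phenoxy]acetylide | [Li]C#COc1c(OC)cc(Oc2c(OC)cc(OC)cc2OC)cc1OC | intermediate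
6 | 2-(ethynyloxy)-1,3-dimethoxy-5-(2,4,6-trimethoxyphenoxy)benzene (A–B ethynyl ether) | C#COc1c(OC)cc(Oc2c(OC)cc(OC)cc2OC)cc1OC | intermediate
7 | 3-hydroxy-4,5-dimethoxybenzaldehyde | O=Cc1cc(O)c(OC)c(OC)c1 | starting material
8 | 3-[(E)-1,2-dichloroethenyloxy]-4,5-dimethoxybenzaldehyde | O=Cc1cc(O/C(Cl)=C\Cl)c(OC)c(OC)c1 | intermediate
9 | 3-[(E)-1,2-dichloroethenyloxy]-4,5-dimethoxyphenyl formate | O=COc1cc(O/C(Cl)=C\Cl)c(OC)c(OC)c1 | intermediate
10 | 3-[(E)-1,2-dichloroethenyloxy]-4,5-dimethoxyphenol (ring D phenol) | Oc1cc(O/C(Cl)=C\Cl)c(OC)c(OC)c1 | intermediate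
11 | squaric acid dichloride, 3,4-dichlorocyclobut-3-ene-1,2-dione | O=C1C(=O)C(Cl)=C1Cl | starting material
12 | 3-chloro-4-{3-[(E)-1,2-dichloroethenyloxy]-4,5-dimethoxyphenoxy}cyclobut-3-ene-1,2-dione | O=C1C(=O)C(Cl)=C1Oc1cc(O/C(Cl)=C\Cl)c(OC)c(OC)c1 | intermediate
13 | 3-{3-[(E)-1,2-dichloroethenyloxy]-4,5-dimethoxyphenoxy}-4-methoxycyclobut-3-ene-1,2-dione (ring D mixed squarate) | O=C1C(=O)C(OC)=C1Oc1cc(O/C(Cl)=C\Cl)c(OC)c(OC)c1 | intermediate
14 | (±)-2-{3-[(E)-1,2-dichloroethenyloxy]-4,5-dimethoxyphenoxy}-4-hydroxy-3-methoxycyclobut-2-en-1-one | O=C1C(Oc2cc(O/C(Cl)=C\Cl)c(OC)c(OC)c2)=C(OC)C1O | intermediate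
15 | (±)-2-{3-[(E)-1,2-dichloroethenyloxy]-4,5-dimethoxyphenoxy}-3,4-dimethoxycyclobut-2-en-1-one (ring D cyclobutenone) | O=C1C(Oc2cc(O/C(Cl)=C\Cl)c(OC)c(OC)c2)=C(OC)C1OC | intermediate
16 | 2,6-dimethoxyphenol | Oc1c(OC)cccc1OC | starting material
17 | 5-bromo-1,2,3-trimethoxybenzene | COc1cc(Br)cc(OC)c1OC | starting material
18 | 5-(2,6-dimethoxyphenoxy)-1,2,3-trimethoxybenzene (F–G ether) | COc1cccc(OC)c1Oc1cc(OC)c(OC)c(OC)c1 | intermediate
19 | 2-[3,5-dimethoxy-4-(3,4,5-trimethoxyphenoxy)phenyl]-4,4,5,5-tetramethyl-1,3,2-dioxaborolane | CC1(C)OB(OC1(C)C)c1cc(OC)c(Oc2cc(OC)c(OC)c(OC)c2)c(OC)c1 | intermediate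
20 | 3,5-dimethoxy-4-(3,4,5-trimethoxyphenoxy)phenol (F–G phenol) | Oc1cc(OC)c(Oc2cc(OC)c(OC)c(OC)c2)c(OC)c1 | intermediate
21 | 3-chloro-4-[3,5-dimethoxy-4-(3,4,5-trimethoxyphenoxy)phenoxy]cyclobut-3-ene-1,2-dione | O=C1C(=O)C(Cl)=C1Oc1cc(OC)c(Oc2cc(OC)c(OC)c(OC)c2)c(OC)c1 | intermediate
22 | 3-[3,5-dimethoxy-4-(3,4,5-trimethoxyphenoxy)phenoxy]-4-methoxycyclobut-3-ene-1,2-dione (F–G mixed squarate) | O=C1C(=O)C(OC)=C1Oc1cc(OC)c(Oc2cc(OC)c(OC)c(OC)c2)c(OC)c1 | intermediate
23 | (±)-2-[3,5-dimethoxy-4-(3,4,5-trimethoxyphenoxy)phenoxy]-4-hydroxy-3-methoxycyclobut-2-en-1-one | O=C1C(Oc2cc(OC)c(Oc3cc(OC)c(OC)c(OC)c3)c(OC)c2)=C(OC)C1O | intermediate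
24 | (±)-2-[3,5-dimethoxy-4-(3,4,5-trimethoxyphenoxy)phenoxy]-3,4-dimethoxycyclobut-2-en-1-one (F–G cyclobutenone) | O=C1C(Oc2cc(OC)c(Oc3cc(OC)c(OC)c(OC)c3)c(OC)c2)=C(OC)C1OC | intermediate
25 | vinylketene from 15: 2-(ring D aryloxy)-3,4-dimethoxybuta-1,3-dien-1-one, 4-methoxy group trans to C2 | O=C=C(Oc1cc(O/C(Cl)=C\Cl)c(OC)c(OC)c1)/C(OC)=C/OC | intermediate
26 | (±)-4-vinylcyclobutenone from 25 and 6: 3-(A–B aryloxy)-4-(ring D aryloxy)-4-(1,2-dimethoxyethenyl)cyclobut-2-en-1-one | O=C1C=C(Oc2c(OC)cc(Oc3c(OC)cc(OC)cc3OC)cc2OC)C1(Oc2cc(O/C(Cl)=C\Cl)c(OC)c(OC)c2)/C(OC)=C/OC | intermediate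
27 | dienylketene: 3-(A–B aryloxy)-4-(ring D aryloxy)-5,6-dimethoxyhexa-1,3,5-trien-1-one, ketene and vinyl groups cis | O=C=C/C(Oc1c(OC)cc(Oc2c(OC)cc(OC)cc2OC)cc1OC)=C(Oc1cc(O/C(Cl)=C\Cl)c(OC)c(OC)c1)\C(OC)=C\OC | intermediate
28 | (±)-cyclohexa-2,4-dienone tautomer of 29: 3-(A–B aryloxy)-4-(ring D aryloxy)-5,6-dimethoxycyclohexa-2,4-dien-1-one | O=C1C=C(Oc2c(OC)cc(Oc3c(OC)cc(OC)cc3OC)cc2OC)C(Oc2cc(O/C(Cl)=C\Cl)c(OC)c(OC)c2)=C(OC)C1OC | intermediate
29 | A–B–C–D tetramer phenol, 4-{3-[(E)-1,2-dichloroethenyloxy]-4,5-dimethoxyphenoxy}-5-[2,6-dimethoxy-4-(2,4,6-trimethoxyphenoxy)phenoxy]-2,3-dimethoxyphenol | Oc1cc(Oc2c(OC)cc(Oc3c(OC)cc(OC)cc3OC)cc2OC)c(Oc2cc(O/C(Cl)=C\Cl)c(OC)c(OC)c2)c(OC)c1OC | intermediate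
30 | A–B–C–D tetramer methyl ether (methyl ether of 29) | COc1cc(Oc2c(OC)cc(Oc3c(OC)cc(OC)cc3OC)cc2OC)c(Oc2cc(O/C(Cl)=C\Cl)c(OC)c(OC)c2)c(OC)c1OC | intermediate
31 | lithium acetylide of the tetramer (O–C≡C–Li at C5 of ring D) | COc1cc(Oc2c(OC)cc(Oc3c(OC)cc(OC)cc3OC)cc2OC)c(Oc2cc(OC#C[Li])c(OC)c(OC)c2)c(OC)c1OC | intermediate
32 | A–B–C–D tetramer ethynyl ether (O–C≡CH at C5 of ring D) | COc1cc(Oc2c(OC)cc(Oc3c(OC)cc(OC)cc3OC)cc2OC)c(Oc2cc(OC#C)c(OC)c(OC)c2)c(OC)c1OC | intermediate
33 | vinylketene from 24: 2-(F–G aryloxy)-3,4-dimethoxybuta-1,3-dien-1-one, 4-methoxy group trans to C2 | O=C=C(Oc1cc(OC)c(Oc2cc(OC)c(OC)c(OC)c2)c(OC)c1)/C(OC)=C/OC | intermediate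
34 | (±)-4-vinylcyclobutenone from 33 and 32: 3-(tetramer aryloxy)-4-(F–G aryloxy)-4-(1,2-dimethoxyethenyl)cyclobut-2-en-1-one | O=C1C=C(Oc2cc(Oc3c(OC)c(OC)c(OC)cc3Oc3c(OC)cc(Oc4c(OC)cc(OC)cc4OC)cc3OC)cc(OC)c2OC)C1(Oc2cc(OC)c(Oc3cc(OC)c(OC)c(OC)c3)c(OC)c2)/C(OC)=C/OC | intermediate
35 | dienylketene: 3-(tetramer aryloxy)-4-(F–G aryloxy)-5,6-dimethoxyhexa-1,3,5-trien-1-one, ketene and vinyl groups cis | O=C=C/C(Oc1cc(Oc2c(OC)c(OC)c(OC)cc2Oc2c(OC)cc(Oc3c(OC)cc(OC)cc3OC)cc2OC)cc(OC)c1OC)=C(Oc1cc(OC)c(Oc2cc(OC)c(OC)c(OC)c2)c(OC)c1)\C(OC)=C\OC | intermediate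
36 | (±)-cyclohexa-2,4-dienone tautomer of 37 | O=C1C=C(Oc2cc(Oc3c(OC)c(OC)c(OC)cc3Oc3c(OC)cc(Oc4c(OC)cc(OC)cc4OC)cc3OC)cc(OC)c2OC)C(Oc2cc(OC)c(Oc3cc(OC)c(OC)c(OC)c3)c(OC)c2)=C(OC)C1OC | intermediate
37 | heptadeca-O-methyl heptamer phenol (free hydroxyl at C3 of ring E) | Oc1cc(Oc2cc(Oc3c(OC)c(OC)c(OC)cc3Oc3c(OC)cc(Oc4c(OC)cc(OC)cc4OC)cc3OC)cc(OC)c2OC)c(Oc2cc(OC)c(Oc3cc(OC)c(OC)c(OC)c3)c(OC)c2)c(OC)c1OC | intermediate
38 | CNP0130704.0, heptameric phlorotannin with eighteen free hydroxyls (achiral) | Oc1cc(O)c(Oc2cc(O)c(Oc3cc(O)c(O)c(O)c3Oc3cc(O)c(O)c(Oc4cc(O)c(O)c(O)c4Oc4cc(O)c(Oc5cc(O)c(O)c(O)c5)c(O)c4)c3)c(O)c2)c(O)c1 | target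

**Count and risks**
Total step count: 18. Longest linear sequence: 10 steps (steps 4 to 8, then 14 to 18).

Steps most likely to fail:

1. Step 17 (step 14 is the same reaction on smaller partners and tests it first). The vinylketene may reclose, dimerise or acylate the product before the aryl ethynyl ether, a weaker nucleophile than an alkyl ynol ether, adds; the terminal ethynyl ether may also polymerise on heating. The fallback sets out from lithium acetylide 31 (step 16 without the methanol quench) and comes back to the route at 38. Addition of 31 to catalogue dimethyl squarate (THF, −78 °C; NH4Cl) would give the 4-(aryloxyethynyl)-4-hydroxy-2,3-dimethoxycyclobutenone F1. Its thermolysis (toluene, 110 °C) is a Moore rearrangement, a ring expansion within one molecule that needs no bimolecular ketene trapping, to the 5-aryloxy-2,3-dimethoxy-1,4-benzoquinone F2. Na2S2O4 would reduce F2 to the hydroquinone F3, and MeI (1 equiv) with K2CO3 would methylate its less hindered hydroxyl to the monomethyl ether F4. A Chan–Lam coupling of the remaining hindered hydroxyl of F4 with boronate 19 (isolated instead of oxidised; Cu(OAc)2, pyridine, air, CH2Cl2) would give the octadeca-O-methyl heptamer F5, which BBr3 as in step 18 would convert into 38.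

2. Step 12 (step 7 is its counterpart in the ring D series). Hydride may add to the wrong carbonyl of the mixed squarate, or add in conjugate fashion and expel the aryloxide. The fallback sets out from phenol 20 and comes back to the route at vinylketene 33 in step 17. Phenol 20 would be alkylated (K2CO3, acetone) with methyl 2-chloro-4-methoxy-3-oxobutanoate F6 (from catalogue methyl 4-methoxy-3-oxobutanoate and SO2Cl2) to the α-aryloxy β-keto ester F7. F7 would be converted into the methyl enol ether F8 (HC(OMe)3, cat. H2SO4, MeOH), saponified to the acid F9 (LiOH, THF–H2O) and turned into the acid chloride F10 ((COCl)2, cat. DMF). Slow addition of Et3N to F10 and 32 in toluene should give 33 by 1,4-dehydrochlorination, the position of the aryloxy group being fixed by the C–O bond made in the alkylation.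

3. Step 18. Cleavage of seventeen methyl ethers may stall as boron aryloxides precipitate, and the pyrogallol-type rings may oxidise in air during isolation. The fallback sets out from 37 and comes back to the route at 38. After the BBr3 treatment the crude polyphenol would be acetylated at once (Ac2O, pyridine) to the octadecaacetate F11, which is stable to air and can be purified on silica and freed from partly methylated material. Acid methanolysis of F11 (HCl in MeOH, argon) would then release 38.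

Further compounds
F1 | step 17 | (±)-4-hydroxy-2,3-dimethoxy-4-[(tetramer aryloxy)ethynyl]cyclobut-2-en-1-one, tetramer aryl bound through the C5 oxygen of ring D | O=C1C(OC)=C(OC)C1(O)C#COc1cc(Oc2c(OC)c(OC)c(OC)cc2Oc2c(OC)cc(Oc3c(OC)cc(OC)cc3OC)cc2OC)cc(OC)c1OC
F2 | step 17 | 2,3-dimethoxy-5-(tetramer aryloxy)-1,4-benzoquinone | O=C1C=C(Oc2cc(Oc3c(OC)c(OC)c(OC)cc3Oc3c(OC)cc(Oc4c(OC)cc(OC)cc4OC)cc3OC)cc(OC)c2OC)C(=O)C(OC)=C1OC
F3 | step 17 | 2,3-dimethoxy-5-(tetramer aryloxy)benzene-1,4-diol | Oc1cc(Oc2cc(Oc3c(OC)c(OC)c(OC)cc3Oc3c(OC)cc(Oc4c(OC)cc(OC)cc4OC)cc3OC)cc(OC)c2OC)c(O)c(OC)c1OC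
F4 | step 17 | 2,3,4-trimethoxy-6-(tetramer aryloxy)phenol (hydroxyl next to the aryloxy group free) | COc1cc(Oc2cc(Oc3c(OC)c(OC)c(OC)cc3Oc3c(OC)cc(Oc4c(OC)cc(OC)cc4OC)cc3OC)cc(OC)c2OC)c(O)c(OC)c1OC
F5 | step 17 | octadeca-O-methyl ether of the target | COc1cc(Oc2cc(Oc3c(OC)c(OC)c(OC)cc3Oc3c(OC)cc(Oc4c(OC)cc(OC)cc4OC)cc3OC)cc(OC)c2OC)c(Oc2cc(OC)c(Oc3cc(OC)c(OC)c(OC)c3)c(OC)c2)c(OC)c1OC
F6 | step 12 | methyl 2-chloro-4-methoxy-3-oxobutanoate (racemic) | COCC(=O)C(Cl)C(=O)OC
F7 | step 12 | methyl 2-[3,5-dimethoxy-4-(3,4,5-trimethoxyphenoxy)phenoxy]-4-methoxy-3-oxobutanoate (racemic) | COCC(=O)C(Oc1cc(OC)c(Oc2cc(OC)c(OC)c(OC)c2)c(OC)c1)C(=O)OC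
F8 | step 12 | methyl 2-[3,5-dimethoxy-4-(3,4,5-trimethoxyphenoxy)phenoxy]-3,4-dimethoxybut-2-enoate (E/Z mixture) | COCC(OC)=C(Oc1cc(OC)c(Oc2cc(OC)c(OC)c(OC)c2)c(OC)c1)C(=O)OC
F9 | step 12 | 2-[3,5-dimethoxy-4-(3,4,5-trimethoxyphenoxy)phenoxy]-3,4-dimethoxybut-2-enoic acid (E/Z mixture) | COCC(OC)=C(Oc1cc(OC)c(Oc2cc(OC)c(OC)c(OC)c2)c(OC)c1)C(=O)O
F10 | step 12 | 2-[3,5-dimethoxy-4-(3,4,5-trimethoxyphenoxy)phenoxy]-3,4-dimethoxybut-2-enoyl chloride (E/Z mixture) | COCC(OC)=C(Oc1cc(OC)c(Oc2cc(OC)c(OC)c(OC)c2)c(OC)c1)C(Cl)=O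
F11 | step 18 | octadeca-O-acetate of the target | CC(=O)Oc1cc(OC(C)=O)c(Oc2cc(OC(C)=O)c(Oc3cc(OC(C)=O)c(OC(C)=O)c(OC(C)=O)c3Oc3cc(OC(C)=O)c(OC(C)=O)c(Oc4cc(OC(C)=O)c(OC(C)=O)c(OC(C)=O)c4Oc4cc(OC(C)=O)c(Oc5cc(OC(C)=O)c(OC(C)=O)c(OC(C)=O)c5)c(OC(C)=O)c4)c3)c(OC(C)=O)c2)c(OC(C)=O)c1
A1 | direct plan | 2-(benzyloxy)-4,6-difluorobenzaldehyde | O=Cc1c(F)cc(F)cc1OCc1ccccc1
A2 | direct plan | perbenzylated A–B–C trimer phenol, 2,3,4-tris(benzyloxy)-6-{2,6-bis(benzyloxy)-4-[2,4,6-tris(benzyloxy)phenoxy]phenoxy}phenol | c9ccccc9COc1cc(OCc9ccccc9)c(Oc2cc(OCc9ccccc9)c(Oc3cc(OCc9ccccc9)c(OCc9ccccc9)c(OCc9ccccc9)c3O)c(OCc9ccccc9)c2)c(OCc9ccccc9)c1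
A3 | direct plan | perbenzylated E–F–G trimer phenol, 3,4,5-tris(benzyloxy)-2-{3,5-bis(benzyloxy)-4-[3,4,5-tris(benzyloxy)phenoxy]phenoxy}phenol | Oc1cc(OCc9ccccc9)c(OCc9ccccc9)c(OCc9ccccc9)c1Oc2cc(OCc9ccccc9)c(Oc3cc(OCc9ccccc9)c(OCc9ccccc9)c(OCc9ccccc9)c3)c(OCc9ccccc9)c2
A4 | direct plan | heptadecabenzyl heptamer aldehyde (formyl group at C4 of ring D) | c9ccccc9COc1cc(OCc9ccccc9)c(Oc2cc(OCc9ccccc9)c(Oc3cc(OCc9ccccc9)c(OCc9ccccc9)c(OCc9ccccc9)c3Oc3cc(OCc9ccccc9)c(C=O)c(Oc4cc(OCc9ccccc9)c(OCc9ccccc9)c(OCc9ccccc9)c4Oc4cc(OCc9ccccc9)c(Oc5cc(OCc9ccccc9)c(OCc9ccccc9)c(OCc9ccccc9)c5)c(OCc9ccccc9)c4)c3)c(OCc9ccccc9)c2)c(OCc9ccccc9)c1
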